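Left-handed and right-handed substrate start level, and the excess between them follows from one ratio: right over left, less one, divided by that ratio plus one. So we follow the gap, the natural logarithm of c(right-handed substrate)/c(left-handed substrate). It starts at zero, and the first rows of east and north-west already show less left-handed substrate than right-handed, the pattern of a kinetic resolution.

common to all: left-handed substrate 20 mM; right-handed substrate 20 mM; free catalyst 0.75 mol%

|  | coupling partner | remark | time |
|---|---|---|---|
| east | 1.7 equiv | run made earlier |  |
| north-west | 3.8 equiv | run made earlier |  |
| spring | 2.50 equiv |  | 6.0 min |
| dusk | 2.50 equiv |  | 1.5 min |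

| run | time / min | right-handed substrate / % | left-handed substrate / % | left-handed product / % |
|---|---|---|---|---|
| east | 1.33 | 48.3 | 32.6 | 14.5 |
| east | 2.50 | 48.8 | 27.1 | 19.6 |
| east | 4.00 | 48.3 | 22.4 | 23.5 |
| east | 5.00 | 47.5 | 20.2 | 26.0 |
| east | 6.00 | 47.1 | 16.3 | 25.8 |
| east | 8.00 | 45.3 | 14.6 | 29.0 |
| north-west | 1.33 | 48.7 | 22.1 | 24.8 |
| north-west | 2.50 | 48.5 | 14.6 | 30.8 |
| north-west | 4.00 | 43.5 | 9.0 | 33.1 |
| north-west | 5.00 | 44.8 | 7.1 | 35.2 |
| north-west | 6.00 | 44.2 | 7.7 | 33.9 |
| north-west | 8.00 | 42.6 | 6.1 | 31.5 |

(standard deviation of a reading: 1 percentage point)

- free catalyst is single-handed; left-handed substrate and right-handed substrate are mirror images of each other, charged as a racemate, each of them at the stated concentration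
- an excess is the difference of the two amounts in percent of their sum
- an excess is below zero if the other one leads

1. the flask that ends with the higher excess of right-handed substrate over left-handed substrate among what is left of the two, or "neither" when 2 percentage points or less lies between them (spring / dusk / neither)
2. excess of right-handed substrate over left-handed substrate among what is left of the two at the end, spring
3. excess of right-handed substrate over left-handed substrate among what is left of the two at the end, dusk

We read the tables row by row. At 1.33 min the gap is 0.393 in east and 0.790 in north-west. At 2.50 min it is 0.588 and 1.20. North-west stands at twice the east gap in the first row and twice in the second, with 2.24 times the coupling partner and the same catalyst loading. We therefore take the gap as a power of the partner charged. On a power law, a charge at the geometric mean of two runs has the geometric mean of their gaps, and that mean charge is 2.54, against 2.50 equiv in spring and dusk. The east gap per minute is less in the second row than in the first, so we stay on the readings and use no rate constant.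

Dusk stops at 1.5 min, between the first two rows. Straight interpolation gives 0.421 for east and 0.850 for north-west. Their geometric mean is 0.598, our gap at the end of dusk, which means an excess of 29.1%. Spring stops on the row at 6.00 min, where the two gaps give 1.36 and an excess of 59.2%. On this reckoning spring leads dusk by more than the margin.

The forecast, made to “scale the observed curves rather than use one rate constant”, says spring, with 59% for spring and 29% for dusk.

The flasks give 58.7% in spring and 28.0% in dusk, so spring ends higher.

    coupling partner + free catalyst + left-handed substrate → free catalyst + left-handed product (k = 65600 L² mol⁻² min⁻¹)
    left-handed substrate ⇌ right-handed substrate (k = 0.0266 min⁻¹)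
    coupling partner + free catalyst + right-handed substrate → free catalyst + right-handed product (k = 367 L² mol⁻² min⁻¹)
    left-handed product ⇌ right-handed product (k = 0.106 min⁻¹)
    coupling partner + free catalyst → spent catalyst (k = 2.65 L mol⁻¹ min⁻¹)

A neighbour flask repeats dusk with 0.19 mol% of free catalyst instead of 0.75 mol%. Both substrate steps of the scheme carry c(free catalyst) as a factor, and spent catalyst after 1.50 min is 17.5% of the catalyst charged in the neighbour flask against 16.3% in dusk. So we shrink our dusk gap in proportion to the loading, to 0.152, which means an excess of 7.59%. That flask ends with 42.6% left-handed substrate and 49.8% right-handed substrate, an excess of 7.83%.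

The runs stem from a simulated flask with made-up constants, noise included.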